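## Retrosynthetic overview

- The target is read as 6β-acetoxy-7α-hydroxylabda-8,13Z-dien-15-ol, (5S,6S,7S,10S). Labdane numbering is used throughout: decalin C1–C10, gem-dimethyl on C4, methyl C17 on C8, methyl C20 on C10, side chain C11–C16 on C9.
- The side chain comes last. C12–C13 is made by B-alkyl Suzuki coupling of the 9-BBN adduct of a C9 vinyl group with a (Z)-3-iodobut-2-enyl silyl ether; the vinyl group comes from a C11 acyl group.
- The 6β-OAc/7α-OH pair goes back to a trans-fused 6-ketone: C7–O by α-face enolate hydroxylation, C6–H by α-face hydride addition, C5–H by protonation of a C5=C6 silyl enol ether.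
- The strategy rests on ring B: its tetrasubstituted C8=C9 alkene lies between quaternary C10 and C7 and is 1,4 to the C6 oxygen. Ring B is therefore the [4+2] adduct of the diene C7=C6(OSi)–C5=C10 and the alkyne C8≡C9 of a but-2-ynoyl pyrazole (new bonds C7–C8 and C9–C10), with C10 set by a chiral copper catalyst.
- Ring order: ring A is bought with β-cyclocitral, ring B is closed in the Diels–Alder step, and no further ring is formed.

Key step: step 5

Assumption: the sense of induction of the copper bis(oxazoline) catalyst on this new diene class cannot be predicted with confidence; the ligand is used as the enantiomer that delivers the 10β-methyl (10S) adduct.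

## Route

Step 1
Reactants: 1 β-cyclocitral
Product: 2 (±)-1-(2,6,6-trimethylcyclohex-1-en-1-yl)ethan-1-ol
Conditions: MeMgBr, Et2O, 0 °C → rt; aq. NH4Cl
Reagents that add atoms: methylmagnesium bromide, C[Mg]Br
Why: Grignard 1,2-addition to the aldehyde, conjugate addition being shut off by the fully substituted β-carbon; the carbinol centre is racemic and is destroyed in step 2.

Step 2
Reactants: 2 (±)-1-(2,6,6-trimethylcyclohex-1-en-1-yl)ethan-1-ol
Product: 3 1-(2,6,6-trimethylcyclohex-1-en-1-yl)ethan-1-one
Conditions: Dess–Martin periodinane, CH2Cl2, rt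
Reagents that add atoms: none
Why: Dess–Martin oxidation of a secondary allylic alcohol under neutral conditions should give the methyl ketone without migration of the ring double bond.

Step 3
Reactants: 3 1-(2,6,6-trimethylcyclohex-1-en-1-yl)ethan-1-one
Product: 4 tert-butyldimethyl{[1-(2,6,6-trimethylcyclohex-1-en-1-yl)ethenyl]oxy}silane (the 2-siloxydiene)
Conditions: TBSOTf, Et3N, CH2Cl2, 0 °C
Reagents that add atoms: tert-butyldimethylsilyl trifluoromethanesulfonate, CC(C)(C)[Si](C)(C)OS(=O)(=O)C(F)(F)F
Why: Soft enolisation of a methyl enone with a silyl triflate and an amine removes a proton from the acetyl methyl group (the kinetic α' site) and should give the cross-conjugated 2-siloxydiene, the standard preparation of such dienes.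

Step 4
Reactants: 5 but-2-ynoic acid; 6 3,5-dimethylpyrazole
Product: 7 1-(3,5-dimethyl-1H-pyrazol-1-yl)but-2-yn-1-one
Conditions: DCC, DMAP (5 mol %), CH2Cl2, 0 °C → rt
Reagents that add atoms: none
Why: Carbodiimide-mediated N-acylation (Steglich type) of the pyrazole N–H at low temperature and without free base should outrun conjugate addition of the pyrazole to the ynoyl unit.

Step 5
Reactants: 4 the 2-siloxydiene; 7 1-(3,5-dimethyl-1H-pyrazol-1-yl)but-2-yn-1-one
Product: 8 (10S)-6-(tert-butyldimethylsilyloxy)-5,8-diene with 10β-methyl and the (3,5-dimethylpyrazol-1-yl)carbonyl group (C11) on C9 (bicyclic Diels–Alder adduct)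
Conditions: Cu(OTf)2 (10 mol %), C2-symmetric 2,2'-(propane-2,2-diyl)bis(4-tert-butyl-4,5-dihydrooxazole) (11 mol %, enantiomer chosen for the 10S adduct), 4 Å MS, CH2Cl2, −40 → 0 °C
Reagents that add atoms: none
Why: Proposed new method: the acyl pyrazole chelates the chiral divalent copper centre through its carbonyl oxygen and N2, which lowers the LUMO of the alkyne π bond conjugated with the carbonyl and holds it in a chiral pocket, so that diene 4 adds in a concerted but strongly asynchronous [4+2] cycloaddition in which C7–C8 leads and C9–C10 follows (in the stepwise limit, a Mukaiyama–Michael addition followed by collapse of the copper allenolate carbon C9 onto the allyl-oxocarbenium terminus C10). The closest known reaction types are the enantioselective Diels–Alder reaction of propioloyl pyrazoles with simple dienes under chiral divalent copper catalysis and the thermal cycloaddition of 1-vinyl-2,6,6-trimethylcyclohexene with acetylenic esters; a tetrasubstituted diene terminus under the catalytic asymmetric conditions is what is new. Ring B closes as the six-membered ring of the suprafacial [4π+2π] cycloaddition through the bonds C7–C8 and C9–C10, ring A being carried in unchanged. The only new stereocentre, C10, is set by which enantiotopic face of the diene meets the ligand-shielded dienophile; there is no endo/exo issue because the dienophile is an alkyne and C8=C9 stays planar. The step needs regioselectivity, which the 2-siloxy group secures by making the CH2 terminus C7 the nucleophilic end, so that it pairs with the β-carbon C8 of the ynoyl unit and the C6 oxygen ends up 1,4 to the C9 acyl group. The tert-butyldimethylsilyl enol ether should survive the mild Lewis acid, and molecular sieves keep water from hydrolysing the diene.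

Step 6
Reactants: 8 the Diels–Alder adduct
Product: 9 (5S,10S)-6-oxo-8-ene with 5α-H, 10β-methyl and the C9 acyl pyrazole (trans-fused ketone)
Conditions: 1 M aq. HCl, THF, 0 °C → rt
Reagents that add atoms: none
Why: Acid hydrolysis of the silyl enol ether protonates C5 from the α face, anti to the 10β-methyl group, and the trans-fused ketone is also the thermodynamic epimer at this enolisable centre, so 5α-H should result, while mild acid avoids migration of the C8=C9 bond.

Step 7
Reactants: 9 the trans-fused 6-ketone
Product: 11 (5S,7S,10S)-7α-hydroxy-6-oxo-8-ene with the C9 acyl pyrazole, via potassium dienolate 10 (not isolated)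
Conditions: KN(SiMe3)2 (1.1 equiv), THF, −78 °C; 2-(phenylsulfonyl)-3-phenyloxaziridine, −78 °C; AcOH quench at −78 °C
Reagents that add atoms: 2-(phenylsulfonyl)-3-phenyloxaziridine, O=S(=O)(c1ccccc1)N1OC1c1ccccc1; KN(SiMe3)2, C[Si](C)(C)N([K])[Si](C)(C)C (its potassium stays only in intermediate 10)
Why: Davis enolate oxidation: kinetic deprotonation takes the C7 methylene (α to C6=O and vinylogous to the C11 carbonyl) instead of the hindered tertiary C5–H, and oxygen transfer to C7 from the α face, along the chair-like axial path anti to the 10β-methyl group, should give the 7α-alcohol, attack at C9 being blocked by the adjacent quaternary centre.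

Step 8
Reactants: 11 the 7α-hydroxy-6-ketone
Product: 12 (5S,7S,10S)-7α-(triethylsilyloxy)-6-oxo-8-ene with the C9 acyl pyrazole
Conditions: TESCl, imidazole, DMF, 0 °C → rt
Reagents that add atoms: chlorotriethylsilane, CC[Si](Cl)(CC)CC
Why: Silylation of the secondary alcohol with a silyl chloride and imidazole, a base too weak to enolise the ketol, should protect O7 without ketol transposition or enol silylation.

Step 9
Reactants: 12 the 7α-silyloxy-6-ketone
Product: 13 (5S,6S,7S,10S)-7α-(triethylsilyloxy)-8-ene-6β,11-diol
Conditions: LiAlH4 (excess), THF, −78 → 0 °C; Rochelle salt work-up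
Reagents that add atoms: none
Why: Hydride reduction under steric approach control: the β face of C6 is closed by the syn-axial 4β- and 10β-methyl groups, so hydride should enter from the α face and give the axial 6β-alcohol, while the same reagent reduces the activated amide (acyl pyrazole) through the aldehyde to the primary allylic alcohol in 1,2-fashion because the β-carbon is tetrasubstituted.

Step 10
Reactants: 13 the 6β,11-diol
Product: 14 (5S,6S,7S,10S)-6β-hydroxy-7α-(triethylsilyloxy)-8-en-11-al
Conditions: activated MnO2, CH2Cl2, rt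
Reagents that add atoms: none
Why: MnO2 oxidises only allylic alcohols, so the primary C11 alcohol should go to the enal while the non-allylic 6β-hydroxyl stays untouched.

Step 11
Reactants: 14 the C11 enal
Product: 15 (5S,6S,7S,10S)-9-vinyl-7α-(triethylsilyloxy)-8-en-6β-ol (C8=C9–C11=C12 diene)
Conditions: Ph3PCH3Br (3 equiv), KN(SiMe3)2 (3 equiv), THF, 0 °C → rt
Reagents that add atoms: methyltriphenylphosphonium bromide, C[P+](c1ccccc1)(c1ccccc1)c1ccccc1.[Br-]
Why: Wittig methylenation of a hindered enal of the β-cyclocitral type is well precedented, and the excess of ylide covers the free 6β-hydroxyl, whose alkoxide cannot take over the trans-diaxial silyl group.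

Step 12
Reactants: 15 the C9 vinyl 6β-alcohol
Product: 16 (5S,6S,7S,10S)-6β-acetoxy-9-vinyl-7α-(triethylsilyloxy)-8-ene
Conditions: Ac2O, DMAP (1 equiv), pyridine, 50 °C
Reagents that add atoms: acetic anhydride, CC(=O)OC(C)=O
Why: DMAP-catalysed acetylation under forcing conditions should esterify the only free hydroxyl, the hindered axial 6β-alcohol, with retention at C6.

Step 13
Reactants: 17 but-2-yn-1-ol
Product: 19 (Z)-3-iodobut-2-en-1-ol, via sodium vinylalanate 18 (not isolated)
Conditions: NaAlH2(OCH2CH2OMe)2 (Red-Al), THF, 0 °C → rt; EtOAc; I2, THF, −78 → 0 °C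
Reagents that add atoms: iodine, II; NaAlH2(OCH2CH2OMe)2, [Na+].[AlH2-](OCCOC)OCCOC (its sodium, aluminium and alkoxy groups stay only in intermediate 18)
Why: Alkoxide-directed trans-hydroalumination of the propargylic alcohol places aluminium on C3 in a five-membered alanate, and iodinolysis with retention should give the (Z)-vinyl iodide as a single isomer.

Step 14
Reactants: 19 (Z)-3-iodobut-2-en-1-ol
Product: 20 (Z)-tert-butyl[(3-iodobut-2-en-1-yl)oxy]dimethylsilane
Conditions: TBSCl, imidazole, CH2Cl2, 0 °C → rt
Reagents that add atoms: tert-butyldimethylsilyl chloride, CC(C)(C)[Si](C)(C)Cl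
Why: Standard silylation of a primary allylic alcohol, which leaves the vinyl iodide and its geometry untouched.

Step 15
Reactants: 16 the C9 vinyl 6β-acetate; 20 the (Z)-vinyl iodide silyl ether
Product: 22 (5S,6S,7S,10S,13Z)-6β-acetoxy-7α-(triethylsilyloxy)-15-(tert-butyldimethylsilyloxy)labda-8,13-diene, via alkyl-9-BBN borane 21 (not isolated)
Conditions: 9-BBN, THF, 0 °C → rt; then 20, PdCl2(dppf) (5 mol %), AsPh3, 3 M aq. K3PO4, DMF, rt
Reagents that add atoms: 9-borabicyclo[3.3.1]nonane (9-BBN), B1C2CCCC1CCC2 (its boron and carbons stay only in intermediate 21)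
Why: 9-BBN hydroborates only the monosubstituted C11=C12 alkene, anti-Markovnikov, leaving the tetrasubstituted C8=C9 bond alone, and the B-alkyl Suzuki–Miyaura coupling should join C12 to C13 with retention of the (Z)-geometry under a base mild enough for the hindered acetate.

Step 16
Reactants: 22 the bis-silyl ether
Product: 23 the target, (5S,6S,7S,10S,13Z)-6β-acetoxylabda-8,13-diene-7α,15-diol
Conditions: HF·pyridine, pyridine, THF, 0 °C → rt
Reagents that add atoms: none
Why: Buffered fluoride desilylation removes both silyl ethers without ionising the allylic C7 position, and the acetate should neither cleave nor migrate because O6 and O7 are trans-diaxial.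

## Compound list

1 | β-cyclocitral | CC1=C(C=O)C(C)(C)CCC1 | starting material
2 | (±)-1-(2,6,6-trimethylcyclohex-1-en-1-yl)ethan-1-ol | CC(O)C1=C(C)CCCC1(C)C | intermediate
3 | 1-(2,6,6-trimethylcyclohex-1-en-1-yl)ethan-1-one | CC(=O)C1=C(C)CCCC1(C)C | intermediate
4 | tert-butyldimethyl{[1-(2,6,6-trimethylcyclohex-1-en-1-yl)ethenyl]oxy}silane (2-siloxydiene) | C=C(O[Si](C)(C)C(C)(C)C)C1=C(C)CCCC1(C)C | intermediate
5 | but-2-ynoic acid | CC#CC(=O)O | starting material
6 | 3,5-dimethylpyrazole | Cc1cc(C)[nH]n1 | starting material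
7 | 1-(3,5-dimethyl-1H-pyrazol-1-yl)but-2-yn-1-one | CC#CC(=O)n1nc(C)cc1C | intermediate
8 | (10S)-6-(tert-butyldimethylsilyloxy)-5,8-diene, 10β-methyl, C9 acyl pyrazole (Diels–Alder adduct) | CC(C)(C)[Si](C)(C)OC1=C2C(C)(C)CCC[C@]2(C)C(C(=O)n3nc(C)cc3C)=C(C)C1 | intermediate
9 | (5S,10S)-6-oxo-8-ene, 5α-H, 10β-methyl, C9 acyl pyrazole | O=C1CC(C)=C(C(=O)n3nc(C)cc3C)[C@@]2(C)CCCC(C)(C)[C@H]12 | intermediate
10 | potassium C6–C7 dienolate of 9 | [K+].[O-]C1=CC(C)=C(C(=O)n3nc(C)cc3C)[C@@]2(C)CCCC(C)(C)[C@H]12 | intermediate (not isolated)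
11 | (5S,7S,10S)-7α-hydroxy-6-oxo-8-ene, C9 acyl pyrazole | O=C1[C@@H](O)C(C)=C(C(=O)n3nc(C)cc3C)[C@@]2(C)CCCC(C)(C)[C@H]12 | intermediate
12 | (5S,7S,10S)-7α-(triethylsilyloxy)-6-oxo-8-ene, C9 acyl pyrazole | O=C1[C@@H](O[Si](CC)(CC)CC)C(C)=C(C(=O)n3nc(C)cc3C)[C@@]2(C)CCCC(C)(C)[C@H]12 | intermediate
13 | (5S,6S,7S,10S)-7α-(triethylsilyloxy)-8-ene-6β,11-diol | O[C@@H]1[C@@H](O[Si](CC)(CC)CC)C(C)=C(CO)[C@@]2(C)CCCC(C)(C)[C@H]12 | intermediate
14 | (5S,6S,7S,10S)-6β-hydroxy-7α-(triethylsilyloxy)-8-en-11-al | O[C@@H]1[C@@H](O[Si](CC)(CC)CC)C(C)=C(C=O)[C@@]2(C)CCCC(C)(C)[C@H]12 | intermediate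
15 | (5S,6S,7S,10S)-9-vinyl-7α-(triethylsilyloxy)-8-en-6β-ol | O[C@@H]1[C@@H](O[Si](CC)(CC)CC)C(C)=C(C=C)[C@@]2(C)CCCC(C)(C)[C@H]12 | intermediate
16 | (5S,6S,7S,10S)-6β-acetoxy-9-vinyl-7α-(triethylsilyloxy)-8-ene | CC(=O)O[C@@H]1[C@@H](O[Si](CC)(CC)CC)C(C)=C(C=C)[C@@]2(C)CCCC(C)(C)[C@H]12 | intermediate
17 | but-2-yn-1-ol | CC#CCO | starting material
18 | sodium cyclic vinylalanate from 17 (aluminium on C3, cis to CH2O) | C/C1=C/CO[Al-]1(OCCOC)OCCOC.[Na+] | intermediate (not isolated)
19 | (Z)-3-iodobut-2-en-1-ol | C/C(I)=C/CO | intermediate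
20 | (Z)-tert-butyl[(3-iodobut-2-en-1-yl)oxy]dimethylsilane | C/C(I)=C/CO[Si](C)(C)C(C)(C)C | intermediate
21 | C12 alkyl-9-BBN borane from 16 | CC(=O)O[C@@H]1[C@@H](O[Si](CC)(CC)CC)C(C)=C(CCB3C4CCCC3CCC4)[C@@]2(C)CCCC(C)(C)[C@H]12 | intermediate (not isolated)
22 | (5S,6S,7S,10S,13Z)-6β-acetoxy-7α-(triethylsilyloxy)-15-(tert-butyldimethylsilyloxy)labda-8,13-diene | CC(=O)O[C@@H]1[C@@H](O[Si](CC)(CC)CC)C(C)=C(CC/C(C)=C\CO[Si](C)(C)C(C)(C)C)[C@@]2(C)CCCC(C)(C)[C@H]12 | intermediate
23 | (5S,6S,7S,10S,13Z)-6β-acetoxylabda-8,13-diene-7α,15-diol (CNP0183298.2) | CC(=O)O[C@@H]1[C@@H](O)C(C)=C(CC/C(C)=C\CO)[C@@]2(C)CCCC(C)(C)[C@H]12 | target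

## Step count and risks

Total step count: 16. Longest linear sequence: 13 steps (steps 1–3, 5–12, 15, 16).

**Step 5 (key step, proposed new method).** The diene may fail to reach the s-cis geometry inside the catalyst pocket because the silyloxy group is pressed against the C4 gem-dimethyl group. The reaction may also divert into an open-chain Mukaiyama–Michael adduct or a [2+2] adduct at the enol ether, or the catalyst may discriminate the diene faces poorly.

Fallback: set out from 4 and 7 and run the uncatalysed thermal cycloaddition (toluene, 120 °C, sealed tube). This is the reaction class by which 1-vinyl-2,6,6-trimethylcyclohexene is known to add acetylenic esters, with the regiochemistry still governed by the siloxy group. It should give the racemic Diels–Alder adduct F1. Hydrolysis as in step 6 gives the racemic trans-fused ketone F2, whose enantiomers are separated by preparative chromatography on a chiral stationary phase. The (5S,10S)-enantiomer is ketone 9, where the route is rejoined.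

**Step 7.** The dienolate may be over-oxidised, the oxidant may approach with insufficient face selectivity, or base may cause ketol transposition or move the C8=C9 bond into conjugation with the ketone.

Fallback: set out from ketone 9 and use a Rubottom oxidation instead of an enolate oxidation. TESOTf/Et3N (CH2Cl2, −78 °C) gives the 6-(triethylsilyloxy)-6,8-diene F3. Dimethyldioxirane (acetone, −78 °C) epoxidises the electron-rich C6=C7 bond from the α face to the silyloxy epoxide F4. This opens with 1,4-silyl shift to the 7α-(triethylsilyloxy) ketone 12, where the route is rejoined without strong base and without a free ketol.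

**Step 9.** Facial selectivity at C6 may erode because the adjacent axial 7α-silyloxy group hinders the α face, and some conjugate reduction of the enoyl unit may occur.

Fallback: set out from ketol 11 and deliver the hydride intramolecularly. Me4NBH(OAc)3 (MeCN/AcOH, −20 °C; hydroxyl-directed Saksena–Evans reduction) binds the 7α-oxygen and delivers hydride to the α face of C6, giving the 6β,7α-diol acyl pyrazole F5. Selective silylation of the more accessible allylic 7α-hydroxyl (TESCl, imidazole, DMF, 0 °C) gives the 6β-hydroxy-7α-(triethylsilyloxy) acyl pyrazole F6. Reduction of the acyl pyrazole alone (LiAlH4, THF, 0 °C) returns to diol 13.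

## Further compounds

F1 | step 5 | racemic Diels–Alder adduct (racemate of 8) | CC(C)(C)[Si](C)(C)OC1=C2C(C)(C)CCCC2(C)C(C(=O)n3nc(C)cc3C)=C(C)C1
F2 | step 5 | racemic trans-fused 6-ketone (racemate of 9, both enantiomers written) | O=C1CC(C)=C(C(=O)n3nc(C)cc3C)[C@@]2(C)CCCC(C)(C)[C@H]12.O=C1CC(C)=C(C(=O)n3nc(C)cc3C)[C@]2(C)CCCC(C)(C)[C@@H]12
F3 | step 7 | (5S,10S)-6-(triethylsilyloxy)-6,8-diene, C9 acyl pyrazole | CC[Si](CC)(CC)OC1=CC(C)=C(C(=O)n3nc(C)cc3C)[C@@]2(C)CCCC(C)(C)[C@H]12
F4 | step 7 | 6α,7α-epoxy-6β-(triethylsilyloxy)-8-ene, C9 acyl pyrazole | CC[Si](CC)(CC)O[C@]1(O4)[C@@H]4C(C)=C(C(=O)n3nc(C)cc3C)[C@@]2(C)CCCC(C)(C)[C@H]12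
F5 | step 9 | (5S,6S,7S,10S)-6β,7α-dihydroxy-8-ene, C9 acyl pyrazole | O[C@@H]1[C@@H](O)C(C)=C(C(=O)n3nc(C)cc3C)[C@@]2(C)CCCC(C)(C)[C@H]12
F6 | step 9 | (5S,6S,7S,10S)-6β-hydroxy-7α-(triethylsilyloxy)-8-ene, C9 acyl pyrazole | O[C@@H]1[C@@H](O[Si](CC)(CC)CC)C(C)=C(C(=O)n3nc(C)cc3C)[C@@]2(C)CCCC(C)(C)[C@H]12
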